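## The problem

Target 21 is a fully substituted 1,4-benzoquinone. With the ring numbered so that C1 and C4 are the carbonyls, C2 and C5 carry methoxy groups, C3 carries a 7-prenylindol-3-yl group and C6 an indol-3-yl group. The two aryl groups differ, so the ring cannot be made by a symmetric dimerisation. The two indoles must be introduced separately, and the methoxy groups must end up para to each other (head-to-tail) and not 2,6. There is no stereocentre and no double bond with a configuration to set, so every selectivity question is one of regiochemistry. Three parts are fragile. The prenyl group is sensitive to strong acid, electrophilic halogen and oxidants. The electron-rich indoles are sensitive to oxidants. The methoxyquinone is a vinylogous ester that hydroxide and other nucleophiles attack and that is easily reduced. The prenyl group at C7 also crowds N1, which limits the choice of N-protecting group on that indole. The enabling feature is that C1(=O)–C2(OMe)=C3(aryl)–C4(=O) is the carbon set of a 3-methoxy-4-arylcyclobutenedione, and C5(OMe)=C6(aryl) is that of an aryl ynol ether. A metal inserted between the two carbonyl carbons can join the two pieces at C1–C6 and C4–C5 and deliver the ring at the quinone oxidation level.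

## Retrosynthesis

**21 to 20.** The last cut is the two N–H bonds, which are masked as N-silyl groups in quinone 20. The masking is needed earlier for the organolithium and organozinc chemistry. Silyl is chosen because fluoride buffered with acetic acid removes it without touching the vinylogous ester or the prenyl group. Sulfonyl or alkyl groups would need base or acid that the quinone or the alkene would not survive.

**20 to 10 and 17 (key cut).** The bonds C1–C6 and C4–C5 are cut. This gives cyclobutenedione 10 (C1–C4, carrying the prenylated indole) and ynol ether 17 (C5 and C6, carrying the plain indole). Forward, cobalt inserts between the carbonyls of 10 to give maleoyl complex 18, which is converted into the more labile complex 19 and takes up 17. The mirror pairing (plain indole on the dione, prenylindole on the ynol ether) is chemically equivalent, but it would put the prenyl group on the most fragile intermediate. Cuts at the indole–quinone bonds would need acid-promoted additions in the presence of the prenyl group and a later adjustment of oxidation level. The cut chosen halves the molecule and asks only one thing of the forward reaction: head-to-tail orientation of the ynol ether.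

**10 to 6 and 7.** The indole C3–cyclobutene bond is cut. Dimethyl squarate 7 is symmetric, so 1,2-addition of the 3-lithioindole 8 (from iodide 6) has no regiochemical issue. The adduct 9 is rearranged by acylation to the 3-methoxy-4-aryl dione. A Friedel–Crafts route with squaric dichloride would expose the prenyl group to HCl.

**6 to 5, 4, 1 and 2.** The N–Si and C3–I bonds are removed in turn, giving 7-prenylindole 4. Its C7–CH2 bond is cut to 7-bromoindole 1 and prenyl bromide 2 through the N,C7-dimetalated indole 3. Iodination is placed before silylation so that the electrophile meets the very nucleophilic free indole (compound 5) and not the alkene.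

**17 to 13 and 14.** The C(sp2)–C(sp) bond is cut. The alkynyl part comes from chloroacetaldehyde dimethyl acetal 14 through lithium methoxyacetylide 15 and zinc reagent 16, which is coupled with iodide 13. The iodide comes from indole 11 through 3-iodoindole 12. The methyl ynol ether is chosen because its methoxy group is already the C5 substituent of the target and because it has no O-alkyl β-hydrogen for thermal fragmentation.

## Roads not taken

**Alternative 1: Larock heteroannulation.** The cut is at N1–C2 and C3–C3a of the prenylated indole. Forward, Pd(OAc)2 would join 2-iodo-6-prenylaniline A1 with the aryl(trimethylsilyl)alkyne A2, built on a tetramethoxybenzene core, to give the 2-silylindole A3.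
- Merits: the annulation reliably places the silyl group at C2 and the aryl group at C3, and the prenylated indole needs no N-protection, so the crowding at N1 that the chosen plan must handle does not arise. In that respect it is the better plan.
- Weak points: the alkyne carbon sits between two ortho methoxy groups, and the aniline is ortho-substituted, so insertion should be slow. The core must be desymmetrised by two sequential couplings. After protodesilylation and Boc removal the quinone has to be freed by oxidative demethylation of a tetramethoxyarene, with two electron-rich indoles and a prenyl group present.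
- Comparison: the route is clearly longer. The chosen plan sets against it that the ring is formed directly at the quinone oxidation level, with no late oxidant.

**Alternative 2: biomimetic Claisen dimerisation.** The cut is at both C(indolyl)–C(carbonyl) ring bonds. Forward, base would make the benzylic carbon of methyl indol-3-ylpyruvate A4 and of its 7-prenyl analogue A5 each acylate the ester of the other, giving dihydroxyquinone A6. O-Methylation would then give 21.
- Merits: it is by far the shortest route (about five steps against nine). Head-to-tail connectivity is built into the bond formation, and no redox step is needed. On step count it beats the chosen plan.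
- Weak points: A4 and A5 are electronically almost identical, so the crossed product can at best be the statistical half of a mixture with two homodimers of similar polarity. The ketone of a pyruvate is more electrophilic than its ester, so aldol self-condensation competes with the Claisen path. The free N–H groups consume base.
- Comparison: the chosen plan differentiates the two halves by construction (one is a dione, the other an alkyne), so no statistical mixture has to be separated.

**Alternative 3: six-electron electrocyclisation.** The cut is at C5–C6 of the prenylated benzo ring. Forward, heating the pyrrole-bound triene A7 and dehydrogenating with DDQ would give the bis-tosyl bisindolyl tetramethoxybenzene A8.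
- Merits: the position of the prenyl group is fixed by the dienyl unit, and the route does not depend on functionalising C7 of an indole.
- Weak points: it builds a benzene ring that is commercially available in 7-bromoindole. The skipped diene of A7 can move into conjugation. The closure needs high temperature, and DDQ threatens the prenyl group. Two N-tosyl groups must then be removed with base, and the core oxidised to the quinone as in Alternative 1.
- Comparison: it is much longer and is better than the chosen plan in no respect that matters for this target.

Key step: step 8

Assumption: complex 19 is drawn as the neutral chloro(pyridine) complex of trivalent cobalt with N,N-bound neutral dimethylglyoxime; the exact ligand set at cobalt does not change the organic outcome.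

## Route

Step 1
Reactants: 1 7-bromo-1H-indole; 2 1-bromo-3-methylbut-2-ene (prenyl bromide)
Product: 4 7-(3-methylbut-2-en-1-yl)-1H-indole (7-prenylindole), via 7-lithioindol-1-ylpotassium 3 (not isolated)
Conditions: KH, THF, 0 °C; t-BuLi (2 equiv), −78 °C; then 2 (1.0 equiv), −78 °C → rt; aq NH4Cl
Reagents that add atoms: none
Why: Deprotonation of N–H and then bromine–lithium exchange gives a C7 aryllithium that should alkylate the primary carbon of prenyl bromide (SN2) much faster than the nitrogen anion does; the second equivalent of t-BuLi destroys the t-BuBr formed.

Step 2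
Reactants: 4 7-prenylindole
Product: 5 3-iodo-7-prenyl-1H-indole
Conditions: I2 (1.0 equiv), KOH, DMF, rt; used at once
Reagents that add atoms: iodine, II
Why: Electrophilic iodination of the indolide at C3, its most nucleophilic carbon; under basic conditions iodine adds only reversibly to the trisubstituted alkene, so the prenyl group should be left alone.

Step 3
Reactants: 5 3-iodo-7-prenyl-1H-indole
Product: 6 1-(tert-butyldimethylsilyl)-3-iodo-7-prenylindole
Conditions: KHMDS, THF, −78 °C; TBSOTf, −78 → 0 °C
Reagents that add atoms: tert-butyldimethylsilyl trifluoromethanesulfonate, CC(C)(C)[Si](C)(C)OS(=O)(=O)C(F)(F)F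
Why: N-Silylation of the potassium indolide; the reactive silyl triflate is chosen because the C7 methylene crowds N1, and the iodine at C3 blocks C-silylation.

Step 4
Reactants: 6 1-(tert-butyldimethylsilyl)-3-iodo-7-prenylindole; 7 dimethyl squarate (3,4-dimethoxycyclobut-3-ene-1,2-dione)
Product: 10 3-methoxy-4-[1-(tert-butyldimethylsilyl)-7-prenylindol-3-yl]cyclobut-3-ene-1,2-dione, via 3-lithio-1-silyl-7-prenylindole 8 (not isolated), via lithium cyclobutenolate adduct 9 (not isolated)
Conditions: t-BuLi (2 equiv), THF, −78 °C; cannulate into 7, THF, −78 °C; (CF3CO)2O, −78 → 0 °C; aq NaHCO3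
Reagents that add atoms: none
Why: Iodine–lithium exchange gives a 3-lithioindole that the bulky N-silyl group keeps at C3; 1,2-addition to the symmetric squarate and trifluoroacetylation of the tertiary alkoxide cause ionisation, allylic transposition and loss of one O-methyl group, the standard squarate route to 3-alkoxy-4-arylcyclobutenediones. The low temperature and prompt trapping should keep the aryllithium from deprotonating the benzylic–allylic CH2.

Step 5
Reactants: 11 1H-indole
Product: 12 3-iodo-1H-indole
Conditions: I2, KOH, DMF, rt; used at once
Reagents that add atoms: iodine, II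
Why: Standard C3 iodination of the indolide; the product is light- and acid-sensitive and is carried forward without storage.

Step 6
Reactants: 12 3-iodo-1H-indole
Product: 13 1-(tert-butyldimethylsilyl)-3-iodoindole
Conditions: NaHMDS, THF, −78 °C; TBSCl, −78 °C → rt
Reagents that add atoms: tert-butyldimethylsilyl chloride, CC(C)(C)[Si](C)(C)Cl
Why: N-Silylation of the sodium indolide stabilises the iodide and removes the acidic N–H ahead of the zinc reagent; a non-nucleophilic amide base avoids halogen–metal exchange.

Step 7
Reactants: 13 1-(tert-butyldimethylsilyl)-3-iodoindole; 14 chloroacetaldehyde dimethyl acetal (2-chloro-1,1-dimethoxyethane)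
Product: 17 1-(tert-butyldimethylsilyl)-3-(methoxyethynyl)indole, via lithium methoxyacetylide 15 (not isolated), via methoxyethynylzinc chloride 16 (not isolated)
Conditions: 14, LiNEt2 (3 equiv, from Et2NH and n-BuLi), THF, 0 °C; ZnCl2, 0 °C; then 13, Pd(PPh3)4 (5 mol %), THF, rt; filtration through base-washed alumina, used at once
Reagents that add atoms: none
Why: Two eliminations and a deprotonation of the chloroacetal by lithium diethylamide give the alkoxyacetylide; transmetalation to zinc and Negishi coupling with the aryl iodide under zerovalent palladium at room temperature form the C(sp2)–C(sp) bond without acid or heat, which the electron-rich ynol ether would not tolerate.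

Step 8
Reactants: 10 3-methoxy-4-[1-(tert-butyldimethylsilyl)-7-prenylindol-3-yl]cyclobut-3-ene-1,2-dione; 17 1-(tert-butyldimethylsilyl)-3-(methoxyethynyl)indole
Product: 20 2,5-dimethoxy-3-[1-(tert-butyldimethylsilyl)indol-3-yl]-6-[1-(tert-butyldimethylsilyl)-7-prenylindol-3-yl]-1,4-benzoquinone, via maleoylcobalt chloride bis(triphenylphosphine) complex 18 (not isolated), via maleoylcobalt chloride dimethylglyoxime pyridine complex 19 (not isolated)
Conditions: ClCo(PPh3)3 (1.1 equiv), PhH, rt; dimethylglyoxime, pyridine, rt; concentrate; then 17 (1.5 equiv), AgBF4 (1.1 equiv), ClCH2CH2Cl, rt → 60 °C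
Reagents that add atoms: none
Why: The monovalent cobalt of ClCo(PPh3)3 adds oxidatively to the strained bond between the two carbonyl carbons of 10 and gives the five-membered diacyl complex 18 of trivalent cobalt; exchange of the phosphines for dimethylglyoxime and pyridine gives the more labile complex 19. AgBF4 removes chloride and opens a site at which ynol ether 17 binds. Migratory insertion of the alkyne into one cobalt–acyl bond gives a seven-membered cobaltacycle, and reductive elimination forms the second C–C bond, so the six-membered ring is closed by reductive elimination at cobalt (a formal [4+2] of the diacyl unit and the alkyne) and appears directly at the quinone oxidation level. The closest known reaction type is the quinone synthesis from maleoyl- and phthaloylcobalt complexes and alkynes. No stereocentre is formed. The selectivity needed is head-to-tail orientation (2,5- and not 2,6-dimethoxy): the bound ynol ether carries electron density on its indolyl-bearing carbon and positive charge on its methoxy-bearing carbon, while the acyl carbon of 19 beside C–OMe is a plain enone acyl and the one beside the indolyl carbon is a less electrophilic vinylogous ester acyl. Pairing the nucleophilic alkyne carbon with the more electrophilic acyl is expected to give the C1–C6 and C4–C5 bonds of 20. The methyl ynol ether has no O-alkyl β-hydrogen, so it cannot fragment thermally to a ketene, and the aprotic medium avoids its hydration.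

Step 9
Reactants: 20 2,5-dimethoxy-3-[1-(tert-butyldimethylsilyl)indol-3-yl]-6-[1-(tert-butyldimethylsilyl)-7-prenylindol-3-yl]-1,4-benzoquinone
Product: 21 2,5-dimethoxy-3-(1H-indol-3-yl)-6-(7-prenyl-1H-indol-3-yl)-1,4-benzoquinone (CNP0256613.0)
Conditions: Bu4NF (2.2 equiv), AcOH (2.2 equiv), THF, 0 °C
Reagents that add atoms: none
Why: Fluoride cleaves both N–Si bonds; acetic acid protonates the indolides so that the medium stays near neutral and the vinylogous ester and the prenyl group are not attacked.

## Compound list

1 | 7-bromo-1H-indole | Brc1cccc2cc[nH]c12 | starting material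
2 | 1-bromo-3-methylbut-2-ene (prenyl bromide) | CC(C)=CCBr | starting material
3 | 7-lithioindol-1-ylpotassium | [Li]c1cccc2ccn([K])c12 | intermediate
4 | 7-(3-methylbut-2-en-1-yl)-1H-indole | CC(C)=CCc1cccc2cc[nH]c12 | intermediate
5 | 3-iodo-7-(3-methylbut-2-en-1-yl)-1H-indole | CC(C)=CCc1cccc2c(I)c[nH]c12 | intermediate
6 | 1-(tert-butyldimethylsilyl)-3-iodo-7-(3-methylbut-2-en-1-yl)indole | CC(C)=CCc1cccc2c(I)cn([Si](C)(C)C(C)(C)C)c12 | intermediate
7 | dimethyl squarate | COC1=C(OC)C(=O)C1=O | starting material
8 | 1-(tert-butyldimethylsilyl)-3-lithio-7-(3-methylbut-2-en-1-yl)indole | CC(C)=CCc1cccc2c([Li])cn([Si](C)(C)C(C)(C)C)c12 | intermediate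
9 | lithium 1-[1-(tert-butyldimethylsilyl)-7-prenylindol-3-yl]-2,3-dimethoxy-4-oxocyclobut-2-en-1-olate (racemic) | COC1=C(OC)C(O[Li])(c2cn([Si](C)(C)C(C)(C)C)c3c(CC=C(C)C)cccc23)C1=O | intermediate
10 | 3-methoxy-4-[1-(tert-butyldimethylsilyl)-7-prenylindol-3-yl]cyclobut-3-ene-1,2-dione | COC1=C(c2cn([Si](C)(C)C(C)(C)C)c3c(CC=C(C)C)cccc23)C(=O)C1=O | intermediate
11 | 1H-indole | c1ccc2[nH]ccc2c1 | starting material
12 | 3-iodo-1H-indole | Ic1c[nH]c2ccccc12 | intermediate
13 | 1-(tert-butyldimethylsilyl)-3-iodoindole | CC(C)(C)[Si](C)(C)n1cc(I)c2ccccc12 | intermediate
14 | chloroacetaldehyde dimethyl acetal | COC(CCl)OC | starting material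
15 | lithium methoxyacetylide | [Li]C#COC | intermediate
16 | methoxyethynylzinc chloride | COC#C[Zn]Cl | intermediate
17 | 1-(tert-butyldimethylsilyl)-3-(methoxyethynyl)indole | COC#Cc1cn([Si](C)(C)C(C)(C)C)c2ccccc12 | intermediate
18 | chlorobis(triphenylphosphine)cobalt diacyl metallacycle (trivalent cobalt) from 10: 1-cobalta-cyclopent-3-ene-2,5-dione with 3-methoxy and 4-[1-(tert-butyldimethylsilyl)-7-prenylindol-3-yl] | COC1=C(c2cn([Si](C)(C)C(C)(C)C)c3c(CC=C(C)C)cccc23)C(=O)[Co-2](Cl)([P+](c2ccccc2)(c2ccccc2)c2ccccc2)([P+](c2ccccc2)(c2ccccc2)c2ccccc2)C1=O | intermediate
19 | chloro(dimethylglyoxime)(pyridine)cobalt diacyl metallacycle (trivalent cobalt) with the same maleoyl ligand as 18 | COC1=C(c2cn([Si](C)(C)C(C)(C)C)c3c(CC=C(C)C)cccc23)C(=O)[Co-3]2(Cl)([n+]3ccccc3)([N+](O)=C(C)C(C)=[N+]2O)C1=O | intermediate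
20 | 2,5-dimethoxy-3-[1-(tert-butyldimethylsilyl)indol-3-yl]-6-[1-(tert-butyldimethylsilyl)-7-prenylindol-3-yl]-1,4-benzoquinone | COC1=C(c2cn([Si](C)(C)C(C)(C)C)c3ccccc23)C(=O)C(OC)=C(c2cn([Si](C)(C)C(C)(C)C)c3c(CC=C(C)C)cccc23)C1=O | intermediate
21 | 2,5-dimethoxy-3-(1H-indol-3-yl)-6-[7-(3-methylbut-2-en-1-yl)-1H-indol-3-yl]-1,4-benzoquinone | COC1=C(c2c[nH]c3ccccc23)C(=O)C(OC)=C(c2c[nH]c3c(CC=C(C)C)cccc23)C1=O | target

## Step count and risks

Total: 9 steps. Longest linear sequence: 6 steps (steps 1, 2, 3, 4, 8, 9); the second branch (steps 5, 6, 7) joins at step 8.

**Step 8 (key step).** The most likely failure is insertion of the ynol ether in the reverse orientation, which would give the 2,6-dimethoxy pattern, because the electronic difference between the two acyl carbons may be small once both are bound to cobalt. The second is destruction of the ynol ether by the silver salt or by traces of acid (hydration or oligomerisation) before it inserts.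
- Fallback: leave the cobalt chemistry and fix the regiochemistry by the substitution pattern of a preformed quinone. It sets out from 11 and 4 and returns at 21. Acid-promoted conjugate addition of 11 to commercial 2,5-dichloro-1,4-benzoquinone and reoxidation with DDQ would give 2,5-dichloro-3-(1H-indol-3-yl)-1,4-benzoquinone F1. A second addition, now of 4 at the only remaining C–H position, and reoxidation would give 2,5-dichloro-3-(1H-indol-3-yl)-6-(7-prenyl-1H-indol-3-yl)-1,4-benzoquinone F2. Displacement of both vinylogous acyl chlorides with NaOMe in methanol would give 21. The price is exposure of the prenyl group to acid, which has to be kept mild.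

**Step 7.** The ynol ether conjugated to an indole is very electron-rich, so hydration to the arylacetate on work-up or on the adsorbent is likely, and so is slow transmetalation of the alkoxyalkynylzinc in the presence of amine and alkoxide.
- Fallback: make the triple bond by elimination instead of coupling. It sets out from 13 and returns at 17. Iodine–lithium exchange and acylation with N-methoxy-N-methyl-2-methoxyacetamide would give 1-[1-(tert-butyldimethylsilyl)indol-3-yl]-2-methoxyethanone F3. Chelation-controlled enolisation with KHMDS and trapping with PhNTf2 would give the (Z)-enol triflate F4, in which H and OTf are anti. KOt-Bu would then eliminate triflate to give 17 under basic conditions throughout.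

**Step 3.** Silylation of N1 next to the C7 methylene may be slow or incomplete because of steric compression, and the strained N–Si bond may be lost during the lithiation and acylation of step 4.
- Fallback: use a planar carbamate and a milder metalation. It sets out from 5 and returns at 21. Boc2O and DMAP would give tert-butyl 3-iodo-7-prenylindole-1-carboxylate F5. Iodine–magnesium exchange with i-PrMgCl·LiCl at low temperature, addition to 7 and treatment with (CF3CO)2O would give tert-butyl 3-(2-methoxy-3,4-dioxocyclobut-1-en-1-yl)-7-prenylindole-1-carboxylate F6. The conditions of step 8 with 17 would give the mixed quinone F7, 2,5-dimethoxy-3-[1-(tert-butyldimethylsilyl)indol-3-yl]-6-[1-(tert-butoxycarbonyl)-7-prenylindol-3-yl]-1,4-benzoquinone. K2CO3 in methanol would remove both N-groups to give 21; methoxide exchange at the quinone methoxy groups is degenerate.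

**Step 1.** Competing attack at the tertiary end of prenyl bromide (SN2′), N-alkylation of the indolide, or bromine–lithium scrambling between the aryllithium and prenyl bromide would lower the yield of the linear C7 product.
- Fallback: replace the organolithium alkylation by a palladium-catalysed Suzuki–Miyaura coupling of 1 with prenylboronic acid pinacol ester, using a ligand chosen for attack at the unsubstituted allyl terminus and K3PO4 as base. It sets out from 1 and returns at 4, with no new intermediate.

## Further compounds

F1 | step 8 | 2,5-dichloro-3-(1H-indol-3-yl)-1,4-benzoquinone | O=C1C=C(Cl)C(=O)C(c2c[nH]c3ccccc23)=C1Cl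
F2 | step 8 | 2,5-dichloro-3-(1H-indol-3-yl)-6-(7-prenyl-1H-indol-3-yl)-1,4-benzoquinone | O=C1C(c2c[nH]c3c(CC=C(C)C)cccc23)=C(Cl)C(=O)C(c2c[nH]c3ccccc23)=C1Cl
F3 | step 7 | 1-[1-(tert-butyldimethylsilyl)indol-3-yl]-2-methoxyethanone | COCC(=O)c1cn([Si](C)(C)C(C)(C)C)c2ccccc12
F4 | step 7 | (Z)-1-[1-(tert-butyldimethylsilyl)indol-3-yl]-2-methoxyethenyl trifluoromethanesulfonate | CO/C=C(\OS(=O)(=O)C(F)(F)F)c1cn([Si](C)(C)C(C)(C)C)c2ccccc12
F5 | step 3 | tert-butyl 3-iodo-7-prenylindole-1-carboxylate | CC(C)=CCc1cccc2c(I)cn(C(=O)OC(C)(C)C)c12
F6 | step 3 | tert-butyl 3-(2-methoxy-3,4-dioxocyclobut-1-en-1-yl)-7-prenylindole-1-carboxylate | COC1=C(c2cn(C(=O)OC(C)(C)C)c3c(CC=C(C)C)cccc23)C(=O)C1=O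
F7 | step 3 | 2,5-dimethoxy-3-[1-(tert-butyldimethylsilyl)indol-3-yl]-6-[1-(tert-butoxycarbonyl)-7-prenylindol-3-yl]-1,4-benzoquinone | COC1=C(c2cn([Si](C)(C)C(C)(C)C)c3ccccc23)C(=O)C(OC)=C(c2cn(C(=O)OC(C)(C)C)c3c(CC=C(C)C)cccc23)C1=O
F0 | step 1 | none | none
A1 | alternative 1 | 2-iodo-6-prenylaniline | Nc1c(I)cccc1CC=C(C)C
A2 | alternative 1 | tert-butyl 3-[2,3,5,6-tetramethoxy-4-(trimethylsilylethynyl)phenyl]indole-1-carboxylate | COc1c(OC)c(C#C[Si](C)(C)C)c(OC)c(OC)c1-c1cn(C(=O)OC(C)(C)C)c2ccccc12
A3 | alternative 1 | tert-butyl 3-[2,3,5,6-tetramethoxy-4-(7-prenyl-2-trimethylsilyl-1H-indol-3-yl)phenyl]indole-1-carboxylate | COc1c(OC)c(c2c([Si](C)(C)C)[nH]c3c(CC=C(C)C)cccc23)c(OC)c(OC)c1c1cn(C(=O)OC(C)(C)C)c2ccccc12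
A4 | alternative 2 | methyl 3-(1H-indol-3-yl)-2-oxopropanoate | COC(=O)C(=O)Cc1c[nH]c2ccccc12
A5 | alternative 2 | methyl 3-(7-prenyl-1H-indol-3-yl)-2-oxopropanoate | COC(=O)C(=O)Cc1c[nH]c2c(CC=C(C)C)cccc12
A6 | alternative 2 | 2,5-dihydroxy-3-(1H-indol-3-yl)-6-(7-prenyl-1H-indol-3-yl)-1,4-benzoquinone | OC1=C(c2c[nH]c3ccccc23)C(=O)C(O)=C(c2c[nH]c3c(CC=C(C)C)cccc23)C1=O
A7 | alternative 3 | 3-{2,3,5,6-tetramethoxy-4-[5-(5-methylhexa-1,4-dien-2-yl)-1-tosyl-4-vinylpyrrol-3-yl]phenyl}-1-tosylindole | C=Cc1c(-c2c(OC)c(OC)c(-c3cn(S(=O)(=O)c4ccc(C)cc4)c4ccccc34)c(OC)c2OC)cn(S(=O)(=O)c2ccc(C)cc2)c1C(=C)CC=C(C)C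
A8 | alternative 3 | 7-prenyl-3-[2,3,5,6-tetramethoxy-4-(1-tosylindol-3-yl)phenyl]-1-tosylindole | COc1c(OC)c(c2cn(S(=O)(=O)c3ccc(C)cc3)c3c(CC=C(C)C)cccc23)c(OC)c(OC)c1c1cn(S(=O)(=O)c2ccc(C)cc2)c2ccccc12
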